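**Plan**
1. Retrosynthetic cuts, in order: the phenol O–benzyl bond, then the C5–CO2Me bond (back to an aryl bromide, a placeholder that lets the C3 ester be reduced alone), then CH2OH back to CO2Me at C3.
2. Key cut: the C3–C3a bond of the dihydrofuran ring O1–C2–C3–C3a–C7a. Returning arene carbon C3a to the exocyclic carboxyl carbon re-opens the five-membered ring to the six-membered pyranone ring of a (2S)-flavanone.
3. Enabling feature: C3 bears both arene carbon C3a and a one-carbon branch, the Ar–CH–CO2R pattern left by an oxidative 1,2-aryl shift of an aryl ketone. O1 sits ortho to C3a and makes it a good migrating carbon.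
4. Last cuts: the C2–aryl bond (chromone + arylboronic acid) and C2 of the chromone (o-hydroxyacetophenone + formamide acetal).
5. Forward order: bought arene A, six-membered pyranone ring (step 2), ring B joined at C2 (step 3), 6→5 contraction (step 4), then reduction, carbonylation and debenzylation.
6. Stereochemistry: C2 (S) comes from the chiral Pd catalyst in step 3. C3 follows from C2 by substrate control in step 4 (anti iodination, then shift with inversion, giving trans).

Key step: step 4

Assumption: the sense of induction in step 3 is carried over from cyclic enones, where the (S)-ligand delivers the aryl group to the face that corresponds to the 2R-flavanone. The (R)-ligand is therefore specified, and the antipodal ligand would be used if the sense proved opposite.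

**Step 1**
Reactants: 1 2'-hydroxy-3'-methoxyacetophenone
Product: 2 1-(5-bromo-2-hydroxy-3-methoxyphenyl)ethanone
Conditions: NBS (1.05 equiv), MeCN, 0 °C to rt
Reagents that add atoms: N-bromosuccinimide O=C1CCC(=O)N1Br
Why: Electrophilic aromatic bromination: the free phenol is the strongest donor and both its ortho positions are blocked (acetyl, methoxy), so bromine should enter para to OH, a position that is also meta to the acetyl group.

**Step 2**
Reactants: 2 1-(5-bromo-2-hydroxy-3-methoxyphenyl)ethanone
Product: 4 6-bromo-8-methoxy-4H-chromen-4-one, via enaminone 3 (not isolated)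
Conditions: Me2NCH(OMe)2, toluene, 100 °C; concentrate; then conc. HCl, CH2Cl2, rt to 40 °C
Reagents that add atoms: N,N-dimethylformamide dimethyl acetal COC(OC)N(C)C
Why: Enaminone chromone synthesis: condensation of the methyl ketone with the formamide acetal gives 3, and acid triggers 6-endo conjugate addition of the phenol followed by loss of dimethylamine, the standard route to 2,3-unsubstituted chromones.

**Step 3**
Reactants: 4 6-bromo-8-methoxy-4H-chromen-4-one; 5 [4-(benzyloxy)-3-methoxyphenyl]boronic acid
Product: 6 (2S)-2-[4-(benzyloxy)-3-methoxyphenyl]-6-bromo-8-methoxychroman-4-one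
Conditions: Pd(OCOCF3)2 (5 mol %), (R)-t-BuPyOx (6 mol %), NH4PF6 (30 mol %), H2O (5 equiv), 5 (2 equiv), ClCH2CH2Cl, 60 °C
Reagents that add atoms: none
Why: Pd(II)/pyridine-oxazoline-catalysed asymmetric conjugate addition of an arylboronic acid to a chromone: the enantiodetermining insertion of C2=C3 into the aryl–Pd bond inside the chiral ligand pocket sets C2 as S, the redox-neutral Pd(II) cycle should leave the aryl bromide alone, and the near-neutral medium avoids retro-oxa-Michael racemisation.

**Step 4**
Reactants: 6 (2S)-2-[4-(benzyloxy)-3-methoxyphenyl]-6-bromo-8-methoxychroman-4-one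
Product: 10 methyl (2S,3S)-2-[4-(benzyloxy)-3-methoxyphenyl]-5-bromo-7-methoxy-2,3-dihydrobenzofuran-3-carboxylate (trans), via enol ether 7 (not isolated), via iodane ketal 8 (not isolated), via orthoester 9 (not isolated)
Conditions: PhI(OAc)2 (1.2 equiv), conc. H2SO4 (0.5 equiv), HC(OMe)3, rt; aq. NaHCO3 work-up
Reagents that add atoms: trimethyl orthoformate COC(OC)OC (OMe of the new ester); water O (carbonyl O of the new ester, on work-up); (diacetoxyiodo)benzene CC(=O)OI(OC(C)=O)c1ccccc1 (atoms only in intermediate 8)
Why: This is the hypervalent-iodine oxidative 1,2-aryl shift of an aryl ketone, known on flavanones as a stereospecific route to trans-2-aryl-2,3-dihydrobenzofuran-3-carboxylates: acid and HC(OMe)3 turn the C4 ketone into enol ether 7, PhI(OAc)2 attacks C3 on the face opposite the equatorial C2 aryl group while methanol caps C4 to give the 2,3-trans iodane ketal 8, arene carbon C4a then moves from C4 to C3 as PhI leaves, and C4, now outside the ring, is held as orthoester 9 until aqueous work-up gives ester 10. The five-membered ring O1–C2–C3–C3a–C7a is closed by the new C3–C3a bond through ipso attack of the arene on C3 (3-exo-tet, bridged phenonium stage) with cleavage of the old C4–C4a bond, so the pyranone ring shrinks by one carbon and no other ring is formed. C2 is not touched and stays S, and C3 is set by substrate control, since anti iodination followed by inversion during the shift places the carboxyl carbon trans to the C2 aryl group, which is also the more stable arrangement. The step needs migration of C4a in preference to migration of the C2 aryl group, to elimination across C2–C3 and to displacement of iodine by methanol. In the diequatorial half-chair of 8 the C4–C4a bond lies antiperiplanar to C3–I whereas the C2 aryl group is gauche to it, O1 ortho to C4a stabilises the bridged cation, and bromine sits meta to C4a where it costs little migratory aptitude. The water-free medium, room temperature and a short reaction time should keep acid-induced opening of the C2–O1 bond, and with it loss of enantiopurity, small.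

**Step 5**
Reactants: 10 methyl (2S,3S)-2-[4-(benzyloxy)-3-methoxyphenyl]-5-bromo-7-methoxy-2,3-dihydrobenzofuran-3-carboxylate
Product: 11 [(2S,3R)-2-[4-(benzyloxy)-3-methoxyphenyl]-5-bromo-7-methoxy-2,3-dihydrobenzofuran-3-yl]methanol
Conditions: DIBAL-H (3 equiv), CH2Cl2, −78 to 0 °C; aq. Rochelle salt
Reagents that add atoms: none
Why: Ester reduction with DIBAL-H: the non-basic hydride should reduce the only ester present at low temperature without deprotonating C3, so neither epimerisation nor E1cB opening of the C2–O1 bond is expected, and the aryl bromide and benzyl ether are inert (the C3 descriptor changes from S to R only because of CIP ranking).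

**Step 6**
Reactants: 11 [(2S,3R)-2-[4-(benzyloxy)-3-methoxyphenyl]-5-bromo-7-methoxy-2,3-dihydrobenzofuran-3-yl]methanol
Product: 12 methyl (2S,3R)-2-[4-(benzyloxy)-3-methoxyphenyl]-3-(hydroxymethyl)-7-methoxy-2,3-dihydrobenzofuran-5-carboxylate
Conditions: Pd(OAc)2 (5 mol %), Xantphos (6 mol %), CO (1 atm), Et3N–MeOH, 70 °C
Reagents that add atoms: carbon monoxide [C-]#[O+]; methanol CO
Why: Palladium-catalysed alkoxycarbonylation of an aryl bromide: oxidative addition, CO insertion and methanolysis of the acyl-palladium species install the C5 ester, methanol in large excess outcompetes the substrate's own primary alcohol, and the protected phenol and non-acidic stereocentres should tolerate the warm amine base.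

**Step 7**
Reactants: 12 methyl (2S,3R)-2-[4-(benzyloxy)-3-methoxyphenyl]-3-(hydroxymethyl)-7-methoxy-2,3-dihydrobenzofuran-5-carboxylate
Product: 13 curlignan, methyl (2S,3R)-2-(4-hydroxy-3-methoxyphenyl)-3-(hydroxymethyl)-7-methoxy-2,3-dihydrobenzofuran-5-carboxylate
Conditions: H2 (1 atm), 10% Pd/C, EtOAc–MeOH, rt, stopped at full conversion
Reagents that add atoms: none
Why: Catalytic hydrogenolysis of an aryl benzyl ether: the unhindered primary O–CH2Ph bond should be cleaved much faster than the secondary, cyclic C2–O1 benzylic bond, as is usual for phenylcoumaran neolignans, and the ester and both stereocentres are untouched.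

**Compound list**
1 | 2'-hydroxy-3'-methoxyacetophenone | CC(=O)c1cccc(OC)c1O | starting material
2 | 1-(5-bromo-2-hydroxy-3-methoxyphenyl)ethanone | CC(=O)c1cc(Br)cc(OC)c1O | intermediate
3 | (E)-1-(5-bromo-2-hydroxy-3-methoxyphenyl)-3-(dimethylamino)prop-2-en-1-one | CN(C)/C=C/C(=O)c1cc(Br)cc(OC)c1O | intermediate
4 | 6-bromo-8-methoxy-4H-chromen-4-one | O=c1ccoc2c(OC)cc(Br)cc12 | intermediate
5 | [4-(benzyloxy)-3-methoxyphenyl]boronic acid | OB(O)c1ccc(OCc2ccccc2)c(OC)c1 | starting material
6 | (2S)-2-[4-(benzyloxy)-3-methoxyphenyl]-6-bromo-8-methoxychroman-4-one | O=C1C[C@@H](c3ccc(OCc4ccccc4)c(OC)c3)Oc2c(OC)cc(Br)cc12 | intermediate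
7 | (2S)-2-[4-(benzyloxy)-3-methoxyphenyl]-6-bromo-4,8-dimethoxy-2H-chromene | COC1=C[C@@H](c3ccc(OCc4ccccc4)c(OC)c3)Oc2c(OC)cc(Br)cc12 | intermediate
8 | 4,4-dimethyl ketal of 6 bearing an acetoxy(phenyl)-λ3-iodanyl group at C3, iodine trans to the C2 aryl group | COC1(OC)[C@H](I(OC(C)=O)c3ccccc3)[C@@H](c3ccc(OCc4ccccc4)c(OC)c3)Oc2c(OC)cc(Br)cc12 | intermediate
9 | (2S,3S)-2-[4-(benzyloxy)-3-methoxyphenyl]-5-bromo-7-methoxy-3-(trimethoxymethyl)-2,3-dihydrobenzofuran | Brc1cc(OC)c2c(c1)[C@H](C(OC)(OC)OC)[C@@H](c1ccc(OCc3ccccc3)c(OC)c1)O2 | intermediate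
10 | methyl (2S,3S)-2-[4-(benzyloxy)-3-methoxyphenyl]-5-bromo-7-methoxy-2,3-dihydrobenzofuran-3-carboxylate (trans) | Brc1cc(OC)c2c(c1)[C@H](C(=O)OC)[C@@H](c1ccc(OCc3ccccc3)c(OC)c1)O2 | intermediate
11 | [(2S,3R)-2-[4-(benzyloxy)-3-methoxyphenyl]-5-bromo-7-methoxy-2,3-dihydrobenzofuran-3-yl]methanol | Brc1cc(OC)c2c(c1)[C@H](CO)[C@@H](c1ccc(OCc3ccccc3)c(OC)c1)O2 | intermediate
12 | methyl (2S,3R)-2-[4-(benzyloxy)-3-methoxyphenyl]-3-(hydroxymethyl)-7-methoxy-2,3-dihydrobenzofuran-5-carboxylate | COC(=O)c1cc(OC)c2c(c1)[C@H](CO)[C@@H](c1ccc(OCc3ccccc3)c(OC)c1)O2 | intermediate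
13 | curlignan, methyl (2S,3R)-2-(4-hydroxy-3-methoxyphenyl)-3-(hydroxymethyl)-7-methoxy-2,3-dihydrobenzofuran-5-carboxylate | COC(=O)c1cc(OC)c2c(c1)[C@H](CO)[C@@H](c1ccc(O)c(OC)c1)O2 | target

Total step count: 7. Longest linear sequence: 7.

**Steps most likely to fail**

Step 4. The electron-rich C2 aryl group may migrate instead of C4a. Elimination across C2–C3, solvolysis of the C3–I bond, oxidation of ring B, or acid-induced opening of the C2–O1 bond with erosion of enantiopurity may also compete.
The fallback keeps the 6→5 contraction but runs it as a Wolff rearrangement, setting out from 6 and returning at 10.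
- The lithium enolate of 6 (LiHMDS, THF, −78 °C) is acylated with CF3CO2CH2CF3 to the 3-trifluoroacetylflavanone F1.
- Detrifluoroacetylative diazo transfer (MsN3, Et3N, H2O, MeCN) should give the 3-diazoflavanone F2.
- Irradiation (365 nm) in MeOH expels nitrogen with migration of C4a to the ring-contracted ketene F3.
- Methanol traps the ketene to give the ester, partly as the cis ester F4.
- Brief equilibration with catalytic NaOMe in MeOH should converge on the more stable trans ester 10.

Step 3. Protodeboronation of the electron-rich boronic acid may outrun the addition, conversion of the donor-substituted chromone may be low, or facial selectivity may be insufficient.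
The fallback replaces catalytic C–C bond formation by a resolution, setting out from 2 and returning at 6.
- Claisen–Schmidt condensation of 2 with commercial 4-benzyloxy-3-methoxybenzaldehyde (O=Cc1ccc(OCc2ccccc2)c(OC)c1; KOH, EtOH, rt) gives the 2'-hydroxychalcone F5.
- NaOAc in refluxing EtOH closes it by oxa-Michael addition to the racemic flavanone F6.
- Kinetic resolution by asymmetric transfer hydrogenation (RuCl[(R,R)-TsDPEN](p-cymene), HCO2H–Et3N, EtOAc, rt, to about half conversion) should reduce the 2R enantiomer to the cis-(2R,4R)-flavan-4-ol F7.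
- The unreacted (2S)-flavanone 6 is then separated by chromatography.

Step 6. Oxidative addition into the electron-rich aryl bromide may be slow, so that hydrodebromination or catalyst decay under CO takes over.
The fallback replaces palladium catalysis by organolithium carboxylation, setting out from 11 and returning at 12.
- n-BuLi (2.2 equiv, THF, −78 °C) deprotonates the alcohol and exchanges bromine for lithium.
- Quenching with CO2 and acidic work-up gives the carboxylic acid F8.
- MeI and KHCO3 in DMF esterify the acid selectively to 12.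

**Further compounds**
F1 | step 4 | (2S)-2-[4-(benzyloxy)-3-methoxyphenyl]-6-bromo-8-methoxy-3-(trifluoroacetyl)chroman-4-one (C3 unassigned, largely enolised) | O=C1C(C(=O)C(F)(F)F)[C@@H](c3ccc(OCc4ccccc4)c(OC)c3)Oc2c(OC)cc(Br)cc12
F2 | step 4 | 2-[4-(benzyloxy)-3-methoxyphenyl]-6-bromo-3-diazo-8-methoxychroman-4-one, C2 arranged in space as in 6 (CIP label becomes R) | O=C1C(=[N+]=[N-])[C@@H](c3ccc(OCc4ccccc4)c(OC)c3)Oc2c(OC)cc(Br)cc12
F3 | step 4 | ketene, 2-[4-(benzyloxy)-3-methoxyphenyl]-5-bromo-7-methoxy-3-(oxomethylidene)-2,3-dihydrobenzofuran, C2 arranged in space as in 6 | O=C=C1[C@@H](c3ccc(OCc4ccccc4)c(OC)c3)Oc2c(OC)cc(Br)cc12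
F4 | step 4 | methyl (2S,3R)-2-[4-(benzyloxy)-3-methoxyphenyl]-5-bromo-7-methoxy-2,3-dihydrobenzofuran-3-carboxylate (cis) | Brc1cc(OC)c2c(c1)[C@@H](C(=O)OC)[C@@H](c1ccc(OCc3ccccc3)c(OC)c1)O2
F5 | step 3 | (E)-3-[4-(benzyloxy)-3-methoxyphenyl]-1-(5-bromo-2-hydroxy-3-methoxyphenyl)prop-2-en-1-one | O=C(/C=C/c1ccc(OCc2ccccc2)c(OC)c1)c1cc(Br)cc(OC)c1O
F6 | step 3 | racemic 2-[4-(benzyloxy)-3-methoxyphenyl]-6-bromo-8-methoxychroman-4-one | O=C1CC(c3ccc(OCc4ccccc4)c(OC)c3)Oc2c(OC)cc(Br)cc12
F7 | step 3 | (2R,4R)-2-[4-(benzyloxy)-3-methoxyphenyl]-6-bromo-8-methoxychroman-4-ol (cis) | O[C@@H]1C[C@H](c3ccc(OCc4ccccc4)c(OC)c3)Oc2c(OC)cc(Br)cc12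
F8 | step 6 | (2S,3R)-2-[4-(benzyloxy)-3-methoxyphenyl]-3-(hydroxymethyl)-7-methoxy-2,3-dihydrobenzofuran-5-carboxylic acid | OC(=O)c1cc(OC)c2c(c1)[C@H](CO)[C@@H](c1ccc(OCc3ccccc3)c(OC)c1)O2
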